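**Retrosynthetic overview**

1. Target 18 ← penta-O-benzyl ether 17 by global hydrogenolysis. No ring is formed anywhere in the route: both benzene rings come from the same aryl bromide 1.
2. Key disconnection: the CH2–C(=O)O bond (C2–C1) of the central 3-(aroyloxy)butanoate. 17 ← formate 6 + isopropenyl ester 16, by an enantioselective anti-Markovnikov hydroesterification that also creates the C3 stereocentre.
3. Enabling feature: the C2 methylene lies between the ester carbonyl C1 and C3, and C3 carries one H, a methyl group and the acyloxy oxygen of the 2,4-dioxygenated 6-alkylbenzoate ring. This is the retron of H/CO2R addition across a 1-methylvinyl (isopropenyl) ester of that benzoic acid.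
4. 16 ← acid 14 + propyne; 14 ← ester 11 by ring formylation and oxidation; 11 and 6 both ← alcohol 5 (from 1 + (R)-propylene oxide); the terminal unit comes from methyl (R)-3-hydroxybutanoate.

Key step: step 9

Remark: 1,3-bis(benzyloxy)-5-bromobenzene 1 is taken as a catalogue compound, the counter-ion of iminium salt 12 is drawn as chloride, and the ligand enantiomer that gives the (R) centre in step 9 is assigned by a model reaction.

**Step 1**
Reactants: 1 1,3-bis(benzyloxy)-5-bromobenzene; 2 (R)-2-methyloxirane ((R)-propylene oxide)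
Product: 5 (R)-1-[3,5-bis(benzyloxy)phenyl]propan-2-ol, via arylmagnesium bromide 3 (not isolated), via bromomagnesium alkoxide 4 (not isolated)
Conditions: Mg, THF, 50 °C; then CuI (10 mol %), 2, −30 → 0 °C; 1 M HCl work-up
Reagents that add atoms: none
Why: Cu-catalysed SN2 opening of a terminal epoxide by an aryl Grignard reagent at the unsubstituted CH2 carbon, so the (R) carbinol centre of 2 is carried into 5 untouched.

**Step 2**
Reactants: 5 (R)-1-[3,5-bis(benzyloxy)phenyl]propan-2-ol
Product: 6 (R)-1-[3,5-bis(benzyloxy)phenyl]propan-2-yl formate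
Conditions: HCO2H, DCC, DMAP (cat.), CH2Cl2, 0 °C → rt
Reagents that add atoms: formic acid OC=O
Why: Steglich-type O-formylation (carbodiimide activation of formic acid with DMAP acyl transfer) acylates the secondary alcohol on oxygen without touching the carbinol C–O bond, so the (R) centre is retained.

**Step 3**
Reactants: 7 methyl (R)-3-hydroxybutanoate
Product: 8 methyl (R)-3-(benzyloxy)butanoate
Conditions: BnOC(=NH)CCl3, TfOH (cat.), CH2Cl2/cyclohexane, 0 °C → rt
Reagents that add atoms: benzyl 2,2,2-trichloroacetimidate N=C(OCc1ccccc1)C(Cl)(Cl)Cl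
Why: Acid-catalysed O-benzylation with a trichloroacetimidate works under non-basic conditions that avoid β-elimination or retro-aldol cleavage of the β-hydroxy ester and leaves the (R) centre untouched.

**Step 4**
Reactants: 8 methyl (R)-3-(benzyloxy)butanoate
Product: 10 (R)-3-(benzyloxy)butanoic acid, via lithium carboxylate 9 (not isolated)
Conditions: LiOH, THF/H2O, 0 °C → rt; then 1 M HCl
Reagents that add atoms: lithium hydroxide [Li+].[OH-]
Why: Saponification of a methyl ester with LiOH at low temperature, followed by acidification, should proceed without β-elimination of the benzyloxy group.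

**Step 5**
Reactants: 5 (R)-1-[3,5-bis(benzyloxy)phenyl]propan-2-ol; 10 (R)-3-(benzyloxy)butanoic acid
Product: 11 (R)-1-[3,5-bis(benzyloxy)phenyl]propan-2-yl (R)-3-(benzyloxy)butanoate
Conditions: DCC, DMAP (cat.), CH2Cl2, 0 °C → rt
Reagents that add atoms: none
Why: Steglich esterification of a secondary alcohol with an unhindered acid whose stereocentre is β to the carbonyl and therefore not epimerisable, so both (R) centres are retained.

**Step 6**
Reactants: 11 (R)-1-[3,5-bis(benzyloxy)phenyl]propan-2-yl (R)-3-(benzyloxy)butanoate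
Product: 13 (R)-1-[3,5-bis(benzyloxy)-2-formylphenyl]propan-2-yl (R)-3-(benzyloxy)butanoate, via aryl iminium chloride 12 (not isolated)
Conditions: POCl3, DMF, 0 → 60 °C; then H2O, 0 °C → rt
Reagents that add atoms: N,N-dimethylformamide CN(C)C=O; water O
Why: Vilsmeier–Haack formylation of the electron-rich 1-alkyl-3,5-dialkoxybenzene ring should occur para to one benzyloxy group and ortho to the other at the position next to the side chain (the site between the two ether oxygens is the more hindered one), and esters and benzyl ethers tolerate the reagent.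

**Step 7**
Reactants: 13 (R)-1-[3,5-bis(benzyloxy)-2-formylphenyl]propan-2-yl (R)-3-(benzyloxy)butanoate
Product: 14 2,4-bis(benzyloxy)-6-[(R)-2-{[(R)-3-(benzyloxy)butanoyl]oxy}propyl]benzoic acid
Conditions: NaClO2, NaH2PO4, 2-methyl-2-butene, t-BuOH/H2O, rt
Reagents that add atoms: sodium chlorite [Na+].[O-]Cl=O
Why: Pinnick oxidation converts the hindered aryl aldehyde into the acid under buffered conditions, with 2-methyl-2-butene trapping HOCl before it can chlorinate the electron-rich ring.

**Step 8**
Reactants: 14 2,4-bis(benzyloxy)-6-[(R)-2-{[(R)-3-(benzyloxy)butanoyl]oxy}propyl]benzoic acid; 15 propyne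
Product: 16 prop-1-en-2-yl 2,4-bis(benzyloxy)-6-[(R)-2-{[(R)-3-(benzyloxy)butanoyl]oxy}propyl]benzoate
Conditions: [RuCl2(p-cymene)]2 (1 mol %), P(2-furyl)3 (2 mol %), Na2CO3 (2 mol %), 15 (excess), toluene, 60 °C, sealed tube
Reagents that add atoms: none
Why: Ru-catalysed Markovnikov addition of a carboxylic acid to a terminal alkyne (carboxylate attack on the internal carbon of Ru-bound propyne) gives the 1-methylvinyl ester, and because the carboxylate oxygen is the nucleophile the two ortho substituents do not hinder it.

**Step 9**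
Reactants: 16 prop-1-en-2-yl 2,4-bis(benzyloxy)-6-[(R)-2-{[(R)-3-(benzyloxy)butanoyl]oxy}propyl]benzoate; 6 (R)-1-[3,5-bis(benzyloxy)phenyl]propan-2-yl formate
Product: 17 (R)-1-[3,5-bis(benzyloxy)phenyl]propan-2-yl (R)-3-{[2,4-bis(benzyloxy)-6-[(R)-2-{[(R)-3-(benzyloxy)butanoyl]oxy}propyl]benzoyl]oxy}butanoate
Conditions: Pd(OAc)2 (5 mol %), the appropriate DTBM-SEGPHOS enantiomer (6 mol %), MsOH (10 mol %), 4 Å MS, toluene, 80 °C, sealed tube
Reagents that add atoms: none
Why: Proposed new method: a cationic chiral Pd–H (from Pd(OAc)2, the bisphosphine and MsOH) should add across the isopropenyl C=C of 16 with hydrogen going to the oxygen-bearing carbon and Pd to the CH2 terminus, after which the Pd–CH2 carbon is joined to the alkoxycarbonyl unit of formate 6 through a Pd–C(=O)OR species (formed by formyl C–H oxidative addition or by recombination of Pd-bound CO and alkoxide, with the same outcome), forming the CH2–C(=O)O bond and returning Pd–H. The closest known reaction types are the Pd-catalysed hydroesterification of alkenes with formate esters, the Pd-catalysed enantioselective hydroalkoxycarbonylation of alkenes, the hydroalkoxycarbonylation of enol esters such as vinyl acetate, and the Ni-catalysed enantioselective hydrocarbamoylation of 1,1-disubstituted alkenes with formamides, which creates a β-stereocentre by the same formal H/C(=O)X addition. No ring is closed. The new stereocentre, C3 of the central butanoate, is set as (R) under catalyst control by the enol ester face to which the ligand-bound Pd–H delivers hydrogen (methyl against aroyloxy, whose carbonyl can bind Pd), the three existing centres being too remote to interfere; the ligand enantiomer that gives (R) is assigned in a model reaction of isopropenyl 2,6-dimethoxybenzoate with isopropyl formate. The step needs linear regioselectivity, which the 1,1-disubstituted alkene secures because carbonylation at the tertiary carbon would have to build a quaternary centre, and it needs the enol ester not to act as an acyl donor, which the two ortho substituents of the aroyl group secure by blocking acyl transfer; Pd–H chain walking in an isopropenyl group is degenerate and the benzyl ethers are inert without H2.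

**Step 10**
Reactants: 17 (R)-1-[3,5-bis(benzyloxy)phenyl]propan-2-yl (R)-3-{[2,4-bis(benzyloxy)-6-[(R)-2-{[(R)-3-(benzyloxy)butanoyl]oxy}propyl]benzoyl]oxy}butanoate
Product: 18 Hansforester J
Conditions: H2 (1 atm), 10% Pd/C, EtOAc, rt
Reagents that add atoms: none
Why: Catalytic hydrogenolysis should cleave the four aryl benzyl ethers and the alkyl benzyl ether while the three esters, whose C–O bonds are homobenzylic or aliphatic, and all four stereocentres stay untouched.

**Compound list**

1 | 1,3-bis(benzyloxy)-5-bromobenzene | Brc1cc(OCc2ccccc2)cc(OCc2ccccc2)c1 | starting material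
2 | (R)-2-methyloxirane ((R)-propylene oxide) | C[C@@H]1CO1 | starting material
3 | [3,5-bis(benzyloxy)phenyl]magnesium bromide | Br[Mg]c1cc(OCc2ccccc2)cc(OCc2ccccc2)c1 | intermediate
4 | bromomagnesium (R)-1-[3,5-bis(benzyloxy)phenyl]propan-2-olate | C[C@H](Cc1cc(OCc2ccccc2)cc(OCc2ccccc2)c1)O[Mg]Br | intermediate
5 | (R)-1-[3,5-bis(benzyloxy)phenyl]propan-2-ol | C[C@H](Cc1cc(OCc2ccccc2)cc(OCc2ccccc2)c1)O | intermediate
6 | (R)-1-[3,5-bis(benzyloxy)phenyl]propan-2-yl formate | C[C@H](Cc1cc(OCc2ccccc2)cc(OCc2ccccc2)c1)OC=O | intermediate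
7 | methyl (R)-3-hydroxybutanoate | COC(=O)C[C@@H](C)O | starting material
8 | methyl (R)-3-(benzyloxy)butanoate | COC(=O)C[C@@H](C)OCc1ccccc1 | intermediate
9 | lithium (R)-3-(benzyloxy)butanoate | [Li+].[O-]C(=O)C[C@@H](C)OCc1ccccc1 | intermediate
10 | (R)-3-(benzyloxy)butanoic acid | OC(=O)C[C@@H](C)OCc1ccccc1 | intermediate
11 | (R)-1-[3,5-bis(benzyloxy)phenyl]propan-2-yl (R)-3-(benzyloxy)butanoate | C[C@H](Cc1cc(OCc2ccccc2)cc(OCc2ccccc2)c1)OC(=O)C[C@@H](C)OCc1ccccc1 | intermediate
12 | N-{[2,4-bis(benzyloxy)-6-[(R)-2-{[(R)-3-(benzyloxy)butanoyl]oxy}propyl]phenyl]methylidene}-N-methylmethanaminium chloride | C[N+](C)=Cc1c(OCc2ccccc2)cc(OCc2ccccc2)cc1C[C@@H](C)OC(=O)C[C@@H](C)OCc1ccccc1.[Cl-] | intermediate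
13 | (R)-1-[3,5-bis(benzyloxy)-2-formylphenyl]propan-2-yl (R)-3-(benzyloxy)butanoate | O=Cc1c(OCc2ccccc2)cc(OCc2ccccc2)cc1C[C@@H](C)OC(=O)C[C@@H](C)OCc1ccccc1 | intermediate
14 | 2,4-bis(benzyloxy)-6-[(R)-2-{[(R)-3-(benzyloxy)butanoyl]oxy}propyl]benzoic acid | OC(=O)c1c(OCc2ccccc2)cc(OCc2ccccc2)cc1C[C@@H](C)OC(=O)C[C@@H](C)OCc1ccccc1 | intermediate
15 | propyne | CC#C | starting material
16 | prop-1-en-2-yl 2,4-bis(benzyloxy)-6-[(R)-2-{[(R)-3-(benzyloxy)butanoyl]oxy}propyl]benzoate | C=C(C)OC(=O)c1c(OCc2ccccc2)cc(OCc2ccccc2)cc1C[C@@H](C)OC(=O)C[C@@H](C)OCc1ccccc1 | intermediate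
17 | (R)-1-[3,5-bis(benzyloxy)phenyl]propan-2-yl (R)-3-{[2,4-bis(benzyloxy)-6-[(R)-2-{[(R)-3-(benzyloxy)butanoyl]oxy}propyl]benzoyl]oxy}butanoate (penta-O-benzyl Hansforester J) | C[C@H](Cc1cc(OCc2ccccc2)cc(OCc2ccccc2)c1)OC(=O)C[C@@H](C)OC(=O)c1c(OCc2ccccc2)cc(OCc2ccccc2)cc1C[C@@H](C)OC(=O)C[C@@H](C)OCc1ccccc1 | intermediate
18 | Hansforester J, (R)-1-(3,5-dihydroxyphenyl)propan-2-yl (R)-3-{[2,4-dihydroxy-6-[(R)-2-{[(R)-3-hydroxybutanoyl]oxy}propyl]benzoyl]oxy}butanoate | C[C@H](Cc1cc(O)cc(O)c1)OC(=O)C[C@@H](C)OC(=O)c1c(O)cc(O)cc1C[C@@H](C)OC(=O)C[C@@H](C)O | target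

**Step count and risks**

Total step count: 10. Longest linear sequence: 8 steps (steps 3, 4, 5, 6, 7, 8, 9, 10 from methyl (R)-3-hydroxybutanoate 7); 7 steps from aryl bromide 1.

Steps most likely to fail:

1. Step 9 (proposed new method). Hydrogen may be delivered to both faces of the enol ester, which would give a mixture of C3 epimers. The formate may also be activated too slowly, or the Pd–alkyl may lose the aroyloxy group by β-elimination before it is carbonylated. The fallback uses known chemistry, sets out from alcohol 5 and acid 14, and comes back to the route at 17. Acetoacetylation of 5 with 2,2,6-trimethyl-4H-1,3-dioxin-4-one (xylene, 130 °C, through acetylketene) should give (R)-1-[3,5-bis(benzyloxy)phenyl]propan-2-yl 3-oxobutanoate F1. Noyori asymmetric hydrogenation of this β-keto ester with RuCl2[(S)-BINAP] (H2, EtOH/CH2Cl2) should give (R)-1-[3,5-bis(benzyloxy)phenyl]propan-2-yl (S)-3-hydroxybutanoate F2. Mitsunobu esterification of F2 with acid 14 (PPh3, DIAD, toluene, 0 °C) inverts the carbinol centre and should give 17 with the (R) configuration; compounds 6 and 16 are then not needed.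

2. Step 8. The hindered carboxylate may add to the Ru-bound alkyne slowly or with mixed regiochemistry (anti-Markovnikov addition giving 1-propenyl esters). The fallback sets out from 14 and comes back at 16. Oxalyl chloride with catalytic DMF (CH2Cl2, 0 °C) should give 2,4-bis(benzyloxy)-6-[(R)-2-{[(R)-3-(benzyloxy)butanoyl]oxy}propyl]benzoyl chloride F3. This acid chloride is then added to the potassium enolate of acetone (KHMDS, acetone, THF, −78 °C, inverse addition), where O-acylation should give enol ester 16.

3. Step 6. Formylation may take place at the ring position between the two benzyloxy groups, or a benzyl ether may be lost under the acidic conditions. The fallback sets out from 11 and comes back at 13. Bromination with NBS (MeCN, 0 °C), para to one benzyloxy group and next to the side chain, should give (R)-1-[3,5-bis(benzyloxy)-2-bromophenyl]propan-2-yl (R)-3-(benzyloxy)butanoate F4. Pd-catalysed reductive carbonylation of F4 (Pd(OAc)2, di(1-adamantyl)-n-butylphosphine, TMEDA, CO/H2, toluene, 100 °C) should then give aldehyde 13.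

**Further compounds**

F1 | step 9 | (R)-1-[3,5-bis(benzyloxy)phenyl]propan-2-yl 3-oxobutanoate | C[C@H](Cc1cc(OCc2ccccc2)cc(OCc2ccccc2)c1)OC(=O)CC(C)=O
F2 | step 9 | (R)-1-[3,5-bis(benzyloxy)phenyl]propan-2-yl (S)-3-hydroxybutanoate | C[C@H](Cc1cc(OCc2ccccc2)cc(OCc2ccccc2)c1)OC(=O)C[C@H](C)O
F3 | step 8 | 2,4-bis(benzyloxy)-6-[(R)-2-{[(R)-3-(benzyloxy)butanoyl]oxy}propyl]benzoyl chloride | O=C(Cl)c1c(OCc2ccccc2)cc(OCc2ccccc2)cc1C[C@@H](C)OC(=O)C[C@@H](C)OCc1ccccc1
F4 | step 6 | (R)-1-[3,5-bis(benzyloxy)-2-bromophenyl]propan-2-yl (R)-3-(benzyloxy)butanoate | Brc1c(OCc2ccccc2)cc(OCc2ccccc2)cc1C[C@@H](C)OC(=O)C[C@@H](C)OCc1ccccc1
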